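**Plan**

- Retrosynthesis: the C1 methyl and the C8a hydroxyl are removed first (back to a C1 ketone, then a C1 methylidene). The C4a–C8a and C4–Br bonds are then cut together, which opens rings B and C to one ten-membered (E,E)-1,5-diene. That ring is cut at C2–C3 (anionic oxy-Cope retron) to a 1-isopropenyl-2-vinylcyclohexanol, whose ring is cut at C4a–C5 (aldol) and at C7–C6 and C7–C8 (two allyl-type additions to an acyl carbon on C1′).
- Forward order: cyclopentane ring A from 2,2-dimethylcyclopentane-1,3-dione, then a cyclohexanone on the acyl carbon C7, ring expansion to the ten-membered ring, both decalin rings in one transannular step, and last the oxygens at C1 and C8a.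
- Feature used: the C4a–C8a bond shared by rings B and C divides a ten-membered carbocycle (C1–C2–C3–C4–C4a–C5–C6–C7–C8–C8a), and bromine on C4 sits beside the methyl-bearing fusion carbon C4a. This is the pattern left when a bromonium ion on a C4=C4a alkene is opened at C4a by C8a of a facing C1=C8a alkene.
- Stereochemistry: C4′ from a CBS reduction followed by SN2 inversion; C2′ from a ligand-controlled conjugate borylation; C1′ from a Frater–Seebach alkylation; C7 from a Felkin–Anh allylation; C4, C4a and C8a from the two (E)-alkenes and the chair–chair transition state selected by C7; C8a–O and C1 from the angular C4a methyl.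

Key step: step 22

Remark: locants C1–C8a (decalin numbered as naphthalene) and C1′–C5′ (cyclopentane, C1′ on C7) are those of the target and are used for the corresponding atoms of every intermediate; "Cyp" is the (2R,4S)-4-bromo-2-[(tert-butyldimethylsilyl)oxy]-1,5,5-trimethylcyclopentyl group of 10 (C1′ methyl trans to the silyloxy group); the ligand enantiomer named in step 5 is assumed to deliver boron cis to bromine, and its antipode would be used if a test reaction showed the opposite sense.

Step 1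
Reactants: 1 2,2-dimethylcyclopentane-1,3-dione
Product: 2 (R)-3-hydroxy-2,2-dimethylcyclopentan-1-one
Conditions: (S)-2-methyl-CBS-oxazaborolidine (10 mol %), BH3·SMe2 (0.6 equiv), THF, −20 °C; MeOH quench
Reagents that add atoms: none
Why: Corey–Bakshi–Shibata reduction of one of the two equivalent carbonyl groups, in which the catalyst distinguishes the quaternary side (large) from the CH2 side (small) and should give the R carbinol, while substoichiometric borane limits diol formation.

Step 2
Reactants: 2 (R)-3-hydroxy-2,2-dimethylcyclopentan-1-one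
Product: 3 (S)-3-bromo-2,2-dimethylcyclopentan-1-one
Conditions: CBr4, PPh3, CH2Cl2, 0 °C to rt
Reagents that add atoms: carbon tetrabromide, BrC(Br)(Br)Br
Why: Appel reaction, an SN2 displacement of the oxyphosphonium group by bromide with inversion, placed on the smallest and least hindered cyclopentanol of the route, where the ketone cannot trigger elimination because its α-carbon towards the carbinol is fully substituted.

Step 3
Reactants: 3 (S)-3-bromo-2,2-dimethylcyclopentan-1-one
Product: 4 (S)-4-bromo-5,5-dimethylcyclopent-1-en-1-yl trifluoromethanesulfonate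
Conditions: Tf2O, 2,6-di-tert-butyl-4-methylpyridine, CH2Cl2, 0 °C to rt
Reagents that add atoms: trifluoromethanesulfonic anhydride, O=S(=O)(OS(=O)(=O)C(F)(F)F)C(F)(F)F
Why: Enol triflate formation from a ketone with triflic anhydride and a hindered pyridine; only one α-carbon carries hydrogen, so a single regioisomer can form and the C–Br stereocentre is not touched.

Step 4
Reactants: 4 (S)-4-bromo-5,5-dimethylcyclopent-1-en-1-yl trifluoromethanesulfonate
Product: 5 methyl (S)-4-bromo-5,5-dimethylcyclopent-1-ene-1-carboxylate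
Conditions: Pd(OAc)2 (5 mol %), 1,3-bis(diphenylphosphino)propane, CO (1 atm), MeOH, Et3N, DMF, 50 °C
Reagents that add atoms: carbon monoxide, [C-]#[O+]; methanol, CO
Why: Palladium-catalysed methoxycarbonylation of an enol triflate (oxidative addition, CO insertion, methanolysis), which is far faster at the alkenyl triflate than any reaction of the hindered secondary alkyl bromide.

Step 5
Reactants: 5 methyl (S)-4-bromo-5,5-dimethylcyclopent-1-ene-1-carboxylate
Product: 7 methyl (2R,4S)-4-bromo-2-hydroxy-5,5-dimethylcyclopentane-1-carboxylate (both C1 epimers), via pinacol boronate 6 (not isolated)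
Conditions: CuCl (5 mol %), NaOt-Bu, (R)-1-[(SP)-2-(diphenylphosphino)ferrocenyl]ethyldicyclohexylphosphine, B2pin2, MeOH, THF, rt; then NaBO3·4H2O, THF/H2O, rt
Reagents that add atoms: bis(pinacolato)diboron, CC1(C)OB(OC1(C)C)B1OC(C)(C)C(C)(C)O1 (boryl group of 6); sodium perborate tetrahydrate, [Na+].[Na+].O[B-]1(O)OO[B-](O)(O)OO1 (hydroxyl oxygen of 7)
Why: Copper-catalysed asymmetric conjugate borylation of an α,β-unsaturated ester puts boron on C2′ under ligand control (the 1,3-related bromide should bias the faces only weakly), and perborate oxidation replaces boron by hydroxyl with retention, giving the 2R alcohol cis to bromine; C1′ is left as a mixture because the next step erases it.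

Step 6
Reactants: 7 methyl (2R,4S)-4-bromo-2-hydroxy-5,5-dimethylcyclopentane-1-carboxylate
Product: 9 methyl (1S,2R,4S)-4-bromo-2-hydroxy-1,5,5-trimethylcyclopentane-1-carboxylate, via dilithium alkoxide enolate 8 (not isolated)
Conditions: LiN(i-Pr)2 (2.2 equiv), THF, −78 to −20 °C; then MeI, HMPA, −78 to −20 °C
Reagents that add atoms: iodomethane, CI
Why: Frater–Seebach alkylation, in which the chelated alkoxide–enolate dianion is methylated on the face away from the C2′ alkoxide, so the new methyl is trans to the hydroxyl and the ester cis to it whatever the C1′ configuration of 7.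

Step 7
Reactants: 9 methyl (1S,2R,4S)-4-bromo-2-hydroxy-1,5,5-trimethylcyclopentane-1-carboxylate
Product: 10 methyl (1S,2R,4S)-4-bromo-2-[(tert-butyldimethylsilyl)oxy]-1,5,5-trimethylcyclopentane-1-carboxylate
Conditions: t-BuMe2SiOSO2CF3, 2,6-lutidine, CH2Cl2, 0 °C to rt
Reagents that add atoms: tert-butyldimethylsilyl trifluoromethanesulfonate, CC(C)(C)[Si](C)(C)OS(=O)(=O)C(F)(F)F
Why: Silylation with a silyl triflate and 2,6-lutidine, the standard conditions for a secondary alcohol next to a quaternary carbon.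

Step 8
Reactants: 10 methyl (1S,2R,4S)-4-bromo-2-[(tert-butyldimethylsilyl)oxy]-1,5,5-trimethylcyclopentane-1-carboxylate
Product: 11 [(1R,2R,4S)-4-bromo-2-[(tert-butyldimethylsilyl)oxy]-1,5,5-trimethylcyclopentyl]methanol (Cyp–CH2OH)
Conditions: i-Bu2AlH (2.5 equiv), CH2Cl2, −78 to 0 °C
Reagents that add atoms: none
Why: Aluminium hydride reduction of the neopentyl ester to the primary alcohol at a temperature where the secondary bromide and the silyl ether are left alone.

Step 9
Reactants: 11 Cyp–CH2OH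
Product: 12 (1S,2R,4S)-4-bromo-2-[(tert-butyldimethylsilyl)oxy]-1,5,5-trimethylcyclopentane-1-carbaldehyde (Cyp–CHO)
Conditions: Dess–Martin periodinane, NaHCO3, CH2Cl2, rt
Reagents that add atoms: none
Why: Dess–Martin oxidation to an aldehyde that has no α-hydrogen and so can neither epimerise nor expel the β-silyloxy group.

Step 10
Reactants: 12 Cyp–CHO; 13 2-methylallylmagnesium chloride
Product: 14 1-Cyp-3-methylbut-3-en-1-ol (carbinol epimers)
Conditions: THF, −78 °C
Reagents that add atoms: 2-methylallylmagnesium chloride, CC(=C)C[Mg]Cl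
Why: Grignard 1,2-addition of an allyl-type reagent to the hindered aldehyde; the new carbinol centre is oxidised in the next step, so its configuration is irrelevant.

Step 11
Reactants: 14 1-Cyp-3-methylbut-3-en-1-ol
Product: 15 1-Cyp-3-methylbut-3-en-1-one
Conditions: Dess–Martin periodinane, NaHCO3, CH2Cl2, 0 °C to rt
Reagents that add atoms: none
Why: Dess–Martin oxidation under buffered neutral conditions gives the β,γ-unsaturated ketone without moving the alkene into conjugation.

Step 12
Reactants: 15 1-Cyp-3-methylbut-3-en-1-one; 16 allylmagnesium bromide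
Product: 17 (4S)-4-Cyp-2-methylhepta-1,6-dien-4-ol (C4 of this name is C7 of the target)
Conditions: Et2O, −78 °C
Reagents that add atoms: allylmagnesium bromide, C=CC[Mg]Br
Why: Grignard 1,2-addition under Felkin–Anh control, with the quaternary C5′ anti to the incoming allyl group and the methallyl arm beside the small C1′ methyl, which should give the 7S carbinol in which the methallyl arm is the future C8 and the allyl group the future C6.

Step 13
Reactants: 17 (4S)-4-Cyp-2-methylhepta-1,6-dien-4-ol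
Product: 18 (4S)-4-Cyp-2-methyl-4-[(triethylsilyl)oxy]hepta-1,6-diene
Conditions: Et3SiOSO2CF3, 2,6-lutidine, CH2Cl2, 0 °C to rt
Reagents that add atoms: triethylsilyl trifluoromethanesulfonate, CC[Si](CC)(CC)OS(=O)(=O)C(F)(F)F
Why: Silyl triflate silylation of the hindered tertiary alcohol, which guards C7–O against retro-aldol cleavage once the carbonyl groups are unveiled and against bromoetherification in step 22.

Step 14
Reactants: 18 (4S)-4-Cyp-2-methyl-4-[(triethylsilyl)oxy]hepta-1,6-diene
Product: 20 (3S)-3-Cyp-5-oxo-3-[(triethylsilyl)oxy]hexanal, via bis-ozonide 19 (not isolated)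
Conditions: O3, CH2Cl2, −78 °C; then PPh3, −78 °C to rt
Reagents that add atoms: ozone, [O-][O+]=O
Why: Ozonolysis with reductive work-up cleaves both terminal alkenes, turning the methallyl arm into the methyl ketone (C8, C8a, C4a) and the allyl arm into the aldehyde (C6, C5), each with loss of formaldehyde.

Step 15
Reactants: 20 (3S)-3-Cyp-5-oxo-3-[(triethylsilyl)oxy]hexanal
Product: 22 (5S)-5-Cyp-5-[(triethylsilyl)oxy]cyclohex-2-en-1-one, via beta-hydroxy ketone 21 (not isolated)
Conditions: Bn2NH·CF3CO2H (20 mol %), toluene, 50 °C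
Reagents that add atoms: none
Why: Intramolecular aldol condensation under amine-salt catalysis, in which the ketone methyl carbon (C4a) is the only nucleophilic carbon able to reach the aldehyde (C5) through a six-membered ring and no strong base is present to expel the β-silyloxy group.

Step 16
Reactants: 22 (5S)-5-Cyp-5-[(triethylsilyl)oxy]cyclohex-2-en-1-one
Product: 23 (5S)-5-Cyp-2-iodo-5-[(triethylsilyl)oxy]cyclohex-2-en-1-one
Conditions: I2, pyridine, CH2Cl2, rt
Reagents that add atoms: iodine, II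
Why: α-Iodination of an enone by conjugate addition of pyridine, iodination of the enolate and elimination, which marks C4a for cross-coupling.

Step 17
Reactants: 23 (5S)-5-Cyp-2-iodo-5-[(triethylsilyl)oxy]cyclohex-2-en-1-one; 24 tributyl(vinyl)stannane
Product: 25 (5S)-5-Cyp-2-ethenyl-5-[(triethylsilyl)oxy]cyclohex-2-en-1-one
Conditions: Pd2(dba)3, AsPh3, CuI, NMP, rt
Reagents that add atoms: tributyl(vinyl)stannane, C=C[Sn](CCCC)(CCCC)CCCC
Why: Stille coupling of an α-iodoenone with a vinylstannane at room temperature, which leaves the alkyl bromide alone; the cross-conjugated dienone is used at once to avoid Diels–Alder dimerisation.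

Step 18
Reactants: 25 (5S)-5-Cyp-2-ethenyl-5-[(triethylsilyl)oxy]cyclohex-2-en-1-one
Product: 27 (2S,5S)-5-Cyp-2-ethenyl-2-methyl-5-[(triethylsilyl)oxy]cyclohexan-1-one, via lithium dienolate 26 (not isolated)
Conditions: Li(s-Bu)3BH, THF, −78 °C; then MeI, HMPA, −78 to −20 °C
Reagents that add atoms: iodomethane, CI
Why: Conjugate reduction followed by enolate alkylation, in which hydride adds to the unsubstituted β-carbon C5 to give the C8a–C4a dienolate regiospecifically (no enolate towards C8 that could expel the C7 silyloxy group) and methyl iodide attacks C4a axially on the face away from the axial C7 silyloxy group, so methyl ends axial and vinyl equatorial.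

Step 19
Reactants: 27 (2S,5S)-5-Cyp-2-ethenyl-2-methyl-5-[(triethylsilyl)oxy]cyclohexan-1-one; 28 isopropenylmagnesium bromide
Product: 29 5-Cyp-2-ethenyl-2-methyl-1-(prop-1-en-2-yl)-5-[(triethylsilyl)oxy]cyclohexan-1-ol (isopropenyl trans to vinyl; hydroxyl axial and cis to the C7 silyloxy group)
Conditions: CeCl3, THF, −78 to 0 °C
Reagents that add atoms: isopropenylmagnesium bromide, CC(=C)[Mg]Br
Why: Organocerium 1,2-addition to a hindered enolisable ketone, in which the axial C7 silyloxy group blocks axial approach, so isopropenyl enters equatorially and trans to the equatorial vinyl group.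

Step 20
Reactants: 29 5-Cyp-2-ethenyl-2-methyl-1-(prop-1-en-2-yl)-5-[(triethylsilyl)oxy]cyclohexan-1-ol
Product: 32 (1Z,5E)-9-Cyp-2,6-dimethyl-9-[(triethylsilyl)oxy]cyclodeca-1,5-dien-1-yl trifluoromethanesulfonate (triflate on C8a), via potassium alkoxide 30 (not isolated), via potassium enolate 31 (not isolated)
Conditions: KH, 18-crown-6, THF, 0 °C to rt; then PhNTf2, −78 °C to rt
Reagents that add atoms: N-phenylbis(trifluoromethanesulfonimide), O=S(=O)(N(c1ccccc1)S(=O)(=O)C(F)(F)F)C(F)(F)F
Why: Anionic oxy-Cope rearrangement of the trans-1,2-dialkenyl alkoxide through a chair transition state with both ring bonds equatorial, which breaks C4a–C8a, joins C2 to C3 and gives the (E)-C4=C4a alkene and the enolate with C8 trans to C2, a geometry that O-triflation then fixes.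

Step 21
Reactants: 32 (1Z,5E)-9-Cyp-2,6-dimethyl-9-[(triethylsilyl)oxy]cyclodeca-1,5-dien-1-yl trifluoromethanesulfonate
Product: 33 (1E,5E)-8-Cyp-1,5-dimethyl-8-[(triethylsilyl)oxy]cyclodeca-1,5-diene (alkenes C4=C4a and C1=C8a; carbinol carbon C7)
Conditions: Pd(OAc)2 (5 mol %), PPh3, HCO2H, n-Bu3N, DMF, rt to 40 °C
Reagents that add atoms: none
Why: Palladium-catalysed formate reduction of an enol triflate replaces the triflate by hydrogen with retention of alkene geometry, under buffered conditions and below the temperature at which (E,E)-cyclodeca-1,5-dienes undergo Cope rearrangement.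

Step 22
Reactants: 33 (1E,5E)-8-Cyp-1,5-dimethyl-8-[(triethylsilyl)oxy]cyclodeca-1,5-diene
Product: 34 4-bromo-7-Cyp-4a-methyl-1-methylidene-7-[(triethylsilyl)oxy]decahydronaphthalene (trans-fused, 8a-H anti to the 4a-methyl; bromine equatorial and syn to the 4a-methyl; silyloxy group axial)
Conditions: 2,4,4,6-tetrabromocyclohexa-2,5-dienone (1.05 equiv), MeNO2, −20 to 0 °C
Reagents that add atoms: 2,4,4,6-tetrabromocyclohexa-2,5-dienone, O=C1C(Br)=CC(Br)(Br)C=C1Br
Why: Bromonium transfer from the dienone to the C4=C4a alkene is followed by Markovnikov opening at C4a by C8a of the C1=C8a alkene held across the ring, and the tertiary C1 cation then loses a methyl proton to the 2,4,6-tribromophenoxide released by the reagent. The closest known reactions are the electrophile-induced transannular cyclisations of (E,E)-germacra-1(10),4-dienes to eudesmanes and the bromonium-initiated cation–olefin cyclisations carried out with this dienone. The single new C4a–C8a bond closes ring C (C1, C2, C3, C4, C4a, C8a) in a 6-endo mode with respect to both alkenes and ring B (C4a, C5, C6, C7, C8, C8a) in a 6-exo mode with respect to both, through the chair–chair crown conformer. Anti addition across the (E)-C4=C4a alkene places bromine on C4 equatorial and syn to the C4a methyl, the (E)-C1=C8a geometry gives the trans ring fusion, and the C7 stereocentre selects the crown conformer that keeps the bulky Cyp group equatorial, which fixes the absolute sense at C4, C4a and C8a. The step needs site selectivity for C4=C4a, secured by reversible bromonium transfer in a non-nucleophilic solvent (only the C4=C4a bromonium has a Markovnikov path to two six-membered rings) and by the C7 silyl ether, which shields the nearer C1=C8a alkene and prevents bromoetherification. Proton loss from the methyl group should be favoured because the bulky phenoxide reaches it most easily while the axial C8a–H lies beside the axial silyloxy group.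

Step 23
Reactants: 34 4-bromo-7-Cyp-4a-methyl-1-methylidene-7-[(triethylsilyl)oxy]decahydronaphthalene
Product: 36 4-bromo-7-Cyp-4a-methyl-7-[(triethylsilyl)oxy]octahydronaphthalen-1(2H)-one (trans-fused), via ozonide 35 (not isolated)
Conditions: O3, CH2Cl2, −78 °C; then PPh3, −78 °C to rt
Reagents that add atoms: ozone, [O-][O+]=O
Why: Ozonolysis with reductive work-up cleaves the only alkene, the exocyclic methylidene, to the C1 ketone and leaves bromides and silyl ethers untouched.

Step 24
Reactants: 36 4-bromo-7-Cyp-4a-methyl-7-[(triethylsilyl)oxy]octahydronaphthalen-1(2H)-one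
Product: 38 4-bromo-7-Cyp-4a-methyl-7-[(triethylsilyl)oxy]-8a-[(trimethylsilyl)oxy]octahydronaphthalen-1(2H)-one (8a-oxygen anti to the 4a-methyl), via trimethylsilyl enol ether 37 (not isolated)
Conditions: Me3SiCl, NaI, Et3N, MeCN, rt; then m-CPBA, NaHCO3, CH2Cl2, −20 °C
Reagents that add atoms: chlorotrimethylsilane, C[Si](C)(C)Cl; 3-chloroperbenzoic acid, OOC(=O)c1cccc(Cl)c1
Why: Rubottom oxidation, in which soft enolisation under equilibrating conditions gives the more substituted C1=C8a silyl enol ether (and avoids a free enolate next to the γ-bromide), and the peracid should attack the face away from the axial C4a methyl, as angular-methyl decalin enol derivatives do, so the new C8a–O bond is trans to that methyl.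

Step 25
Reactants: 38 4-bromo-7-Cyp-4a-methyl-7-[(triethylsilyl)oxy]-8a-[(trimethylsilyl)oxy]octahydronaphthalen-1(2H)-one
Product: 39 4-bromo-7-Cyp-1,4a-dimethyl-7-[(triethylsilyl)oxy]-8a-[(trimethylsilyl)oxy]decahydronaphthalen-1-ol (C1 hydroxyl axial, cis to the 4a-methyl)
Conditions: MeMgBr, THF, −78 to 0 °C
Reagents that add atoms: methylmagnesium bromide, C[Mg]Br
Why: Grignard 1,2-addition in which axial approach to C1 is blocked by the 1,3-diaxial C4a methyl, so methyl enters equatorially and the hydroxyl ends axial, trans to the C8a oxygen as in the target.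

Step 26
Reactants: 39 4-bromo-7-Cyp-1,4a-dimethyl-7-[(triethylsilyl)oxy]-8a-[(trimethylsilyl)oxy]decahydronaphthalen-1-ol
Product: 40 (1S,4R,4aR,7S,8aS)-4-bromo-7-[(1S,2R,4S)-4-bromo-2-hydroxy-1,5,5-trimethylcyclopentyl]-1,4a-dimethyloctahydronaphthalene-1,7,8a(2H)-triol (CNP0390567.2)
Conditions: HF·pyridine, THF, 0 °C to rt
Reagents that add atoms: none
Why: Fluoride-mediated desilylation removes the trimethylsilyl, triethylsilyl and tert-butyldimethylsilyl groups under conditions that should leave the two secondary bromides and the tertiary alcohols unchanged.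

**Compound list**

1 | 2,2-dimethylcyclopentane-1,3-dione | CC1(C)C(=O)CCC1=O | starting material
2 | (R)-3-hydroxy-2,2-dimethylcyclopentan-1-one | CC1(C)[C@H](O)CCC1=O | intermediate
3 | (S)-3-bromo-2,2-dimethylcyclopentan-1-one | CC1(C)[C@@H](Br)CCC1=O | intermediate
4 | (S)-4-bromo-5,5-dimethylcyclopent-1-en-1-yl trifluoromethanesulfonate | CC1(C)[C@@H](Br)CC=C1OS(=O)(=O)C(F)(F)F | intermediate
5 | methyl (S)-4-bromo-5,5-dimethylcyclopent-1-ene-1-carboxylate | CC1(C)[C@@H](Br)CC=C1C(=O)OC | intermediate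
6 | methyl (2R,4S)-4-bromo-5,5-dimethyl-2-(4,4,5,5-tetramethyl-1,3,2-dioxaborolan-2-yl)cyclopentane-1-carboxylate (C1 epimers) | CC1(C)[C@@H](Br)C[C@@H](B2OC(C)(C)C(C)(C)O2)C1C(=O)OC | intermediate (not isolated)
7 | methyl (2R,4S)-4-bromo-2-hydroxy-5,5-dimethylcyclopentane-1-carboxylate (C1 epimers) | CC1(C)[C@@H](Br)C[C@@H](O)C1C(=O)OC | intermediate
8 | dilithium alkoxide enolate of 7 | CC1(C)[C@@H](Br)C[C@@H]([O-])C1=C([O-])OC.[Li+].[Li+] | intermediate (not isolated)
9 | methyl (1S,2R,4S)-4-bromo-2-hydroxy-1,5,5-trimethylcyclopentane-1-carboxylate | CC1(C)[C@@H](Br)C[C@@H](O)[C@@]1(C)C(=O)OC | intermediate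
10 | methyl (1S,2R,4S)-4-bromo-2-[(tert-butyldimethylsilyl)oxy]-1,5,5-trimethylcyclopentane-1-carboxylate | CC1(C)[C@@H](Br)C[C@@H](O[Si](C)(C)C(C)(C)C)[C@@]1(C)C(=O)OC | intermediate
11 | [(1R,2R,4S)-4-bromo-2-[(tert-butyldimethylsilyl)oxy]-1,5,5-trimethylcyclopentyl]methanol | CC1(C)[C@@H](Br)C[C@@H](O[Si](C)(C)C(C)(C)C)[C@@]1(C)CO | intermediate
12 | (1S,2R,4S)-4-bromo-2-[(tert-butyldimethylsilyl)oxy]-1,5,5-trimethylcyclopentane-1-carbaldehyde | CC1(C)[C@@H](Br)C[C@@H](O[Si](C)(C)C(C)(C)C)[C@@]1(C)C=O | intermediate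
13 | 2-methylallylmagnesium chloride | CC(=C)C[Mg]Cl | starting material
14 | 1-Cyp-3-methylbut-3-en-1-ol (carbinol epimers) | CC1(C)[C@@H](Br)C[C@@H](O[Si](C)(C)C(C)(C)C)[C@@]1(C)C(O)CC(C)=C | intermediate
15 | 1-Cyp-3-methylbut-3-en-1-one | CC1(C)[C@@H](Br)C[C@@H](O[Si](C)(C)C(C)(C)C)[C@@]1(C)C(=O)CC(C)=C | intermediate
16 | allylmagnesium bromide | C=CC[Mg]Br | starting material
17 | (4S)-4-Cyp-2-methylhepta-1,6-dien-4-ol | CC1(C)[C@@H](Br)C[C@@H](O[Si](C)(C)C(C)(C)C)[C@@]1(C)[C@](CC(C)=C)(O)CC=C | intermediate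
18 | (4S)-4-Cyp-2-methyl-4-[(triethylsilyl)oxy]hepta-1,6-diene | CC1(C)[C@@H](Br)C[C@@H](O[Si](C)(C)C(C)(C)C)[C@@]1(C)[C@](CC(C)=C)(O[Si](CC)(CC)CC)CC=C | intermediate
19 | bis(1,2,4-trioxolane) from 18 (both alkenes ozonised) | CC1(C)[C@@H](Br)C[C@@H](O[Si](C)(C)C(C)(C)C)[C@@]1(C)[C@](CC1(C)OCOO1)(O[Si](CC)(CC)CC)CC1OCOO1 | intermediate (not isolated)
20 | (3S)-3-Cyp-5-oxo-3-[(triethylsilyl)oxy]hexanal | CC1(C)[C@@H](Br)C[C@@H](O[Si](C)(C)C(C)(C)C)[C@@]1(C)[C@](CC(C)=O)(O[Si](CC)(CC)CC)CC=O | intermediate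
21 | 5-Cyp-3-hydroxy-5-[(triethylsilyl)oxy]cyclohexan-1-one (aldol, C3 epimers) | CC1(C)[C@@H](Br)C[C@@H](O[Si](C)(C)C(C)(C)C)[C@@]1(C)[C@]1(O[Si](CC)(CC)CC)CC(O)CC(=O)C1 | intermediate (not isolated)
22 | (5S)-5-Cyp-5-[(triethylsilyl)oxy]cyclohex-2-en-1-one | CC1(C)[C@@H](Br)C[C@@H](O[Si](C)(C)C(C)(C)C)[C@@]1(C)[C@]1(O[Si](CC)(CC)CC)CC=CC(=O)C1 | intermediate
23 | (5S)-5-Cyp-2-iodo-5-[(triethylsilyl)oxy]cyclohex-2-en-1-one | CC1(C)[C@@H](Br)C[C@@H](O[Si](C)(C)C(C)(C)C)[C@@]1(C)[C@]1(O[Si](CC)(CC)CC)CC=C(I)C(=O)C1 | intermediate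
24 | tributyl(vinyl)stannane | C=C[Sn](CCCC)(CCCC)CCCC | starting material
25 | (5S)-5-Cyp-2-ethenyl-5-[(triethylsilyl)oxy]cyclohex-2-en-1-one | CC1(C)[C@@H](Br)C[C@@H](O[Si](C)(C)C(C)(C)C)[C@@]1(C)[C@]1(O[Si](CC)(CC)CC)CC=C(C=C)C(=O)C1 | intermediate
26 | lithium dienolate from 25 (C8a–O, C8a=C4a, vinyl on C4a) | CC1(C)[C@@H](Br)C[C@@H](O[Si](C)(C)C(C)(C)C)[C@@]1(C)[C@]1(O[Si](CC)(CC)CC)CCC(C=C)=C([O-])C1.[Li+] | intermediate (not isolated)
27 | (2S,5S)-5-Cyp-2-ethenyl-2-methyl-5-[(triethylsilyl)oxy]cyclohexan-1-one | CC1(C)[C@@H](Br)C[C@@H](O[Si](C)(C)C(C)(C)C)[C@@]1(C)[C@]1(O[Si](CC)(CC)CC)CC[C@@](C)(C=C)C(=O)C1 | intermediate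
28 | isopropenylmagnesium bromide | CC(=C)[Mg]Br | starting material
29 | 5-Cyp-2-ethenyl-2-methyl-1-(prop-1-en-2-yl)-5-[(triethylsilyl)oxy]cyclohexan-1-ol (isopropenyl trans to vinyl) | CC1(C)[C@@H](Br)C[C@@H](O[Si](C)(C)C(C)(C)C)[C@@]1(C)[C@]1(O[Si](CC)(CC)CC)CC[C@@](C)(C=C)[C@](O)(C(C)=C)C1 | intermediate
30 | potassium alkoxide of 29 | CC1(C)[C@@H](Br)C[C@@H](O[Si](C)(C)C(C)(C)C)[C@@]1(C)[C@]1(O[Si](CC)(CC)CC)CC[C@@](C)(C=C)[C@]([O-])(C(C)=C)C1.[K+] | intermediate (not isolated)
31 | potassium enolate of the ten-membered (E)-enone (C8a–O, C8a=C1) | CC1(C)[C@@H](Br)C[C@@H](O[Si](C)(C)C(C)(C)C)[C@@]1(C)[C@]1(O[Si](CC)(CC)CC)CC/C(C)=C/CC/C(C)=C(\[O-])/C1.[K+] | intermediate (not isolated)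
32 | (1Z,5E)-9-Cyp-2,6-dimethyl-9-[(triethylsilyl)oxy]cyclodeca-1,5-dien-1-yl trifluoromethanesulfonate | CC1(C)[C@@H](Br)C[C@@H](O[Si](C)(C)C(C)(C)C)[C@@]1(C)[C@]1(O[Si](CC)(CC)CC)CC/C(C)=C/CC/C(C)=C(\OS(=O)(=O)C(F)(F)F)/C1 | intermediate
33 | (1E,5E)-8-Cyp-1,5-dimethyl-8-[(triethylsilyl)oxy]cyclodeca-1,5-diene | CC1(C)[C@@H](Br)C[C@@H](O[Si](C)(C)C(C)(C)C)[C@@]1(C)[C@]1(O[Si](CC)(CC)CC)CC/C(C)=C/CC/C(C)=C/C1 | intermediate (key-step precursor)
34 | 4-bromo-7-Cyp-4a-methyl-1-methylidene-7-[(triethylsilyl)oxy]decahydronaphthalene (trans-fused) | CC1(C)[C@@H](Br)C[C@@H](O[Si](C)(C)C(C)(C)C)[C@@]1(C)[C@]1(O[Si](CC)(CC)CC)CC[C@@]2(C)[C@H](Br)CCC(=C)[C@@H]2C1 | intermediate (key-step product)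
35 | spiro-1,2,4-trioxolane (ozonide) of 34 at C1 | CC1(C)[C@@H](Br)C[C@@H](O[Si](C)(C)C(C)(C)C)[C@@]1(C)[C@]1(O[Si](CC)(CC)CC)CC[C@@]2(C)[C@H](Br)CCC3(OCOO3)[C@@H]2C1 | intermediate (not isolated)
36 | 4-bromo-7-Cyp-4a-methyl-7-[(triethylsilyl)oxy]octahydronaphthalen-1(2H)-one (trans-fused) | CC1(C)[C@@H](Br)C[C@@H](O[Si](C)(C)C(C)(C)C)[C@@]1(C)[C@]1(O[Si](CC)(CC)CC)CC[C@@]2(C)[C@H](Br)CCC(=O)[C@@H]2C1 | intermediate
37 | C1=C8a trimethylsilyl enol ether of 36 | CC1(C)[C@@H](Br)C[C@@H](O[Si](C)(C)C(C)(C)C)[C@@]1(C)[C@]1(O[Si](CC)(CC)CC)CC[C@@]2(C)[C@H](Br)CCC(O[Si](C)(C)C)=C2C1 | intermediate (not isolated)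
38 | 4-bromo-7-Cyp-4a-methyl-7-[(triethylsilyl)oxy]-8a-[(trimethylsilyl)oxy]octahydronaphthalen-1(2H)-one | CC1(C)[C@@H](Br)C[C@@H](O[Si](C)(C)C(C)(C)C)[C@@]1(C)[C@]1(O[Si](CC)(CC)CC)CC[C@@]2(C)[C@H](Br)CCC(=O)[C@]2(O[Si](C)(C)C)C1 | intermediate
39 | 4-bromo-7-Cyp-1,4a-dimethyl-7-[(triethylsilyl)oxy]-8a-[(trimethylsilyl)oxy]decahydronaphthalen-1-ol | CC1(C)[C@@H](Br)C[C@@H](O[Si](C)(C)C(C)(C)C)[C@@]1(C)[C@]1(O[Si](CC)(CC)CC)CC[C@@]2(C)[C@H](Br)CC[C@](C)(O)[C@]2(O[Si](C)(C)C)C1 | intermediate
40 | (1S,4R,4aR,7S,8aS)-4-bromo-7-[(1S,2R,4S)-4-bromo-2-hydroxy-1,5,5-trimethylcyclopentyl]-1,4a-dimethyloctahydronaphthalene-1,7,8a(2H)-triol | CC1(C)[C@@H](Br)C[C@@H](O)[C@@]1(C)[C@]1(O)CC[C@@]2(C)[C@H](Br)CC[C@](C)(O)[C@]2(O)C1 | target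

**Totals**

Total step count: 26. Longest linear sequence: 26 steps (1 to 40); the route is fully linear.

**Steps most likely to fail**

Step 22. The C1 cation may lose a ring proton (from C2 or C8a) instead of a methyl proton, which would spread the material over alkene isomers. The fallback sets out from 33 and changes the way the cation is terminated. N-Bromosuccinimide in aqueous acetone should give the transannular bromohydration product, the tertiary alcohol F1, by capture of the cation by water from the equatorial side away from the C4a methyl. Its equatorial leaving group has no antiperiplanar ring hydrogen, so anti elimination with SOCl2 in pyridine can only take a methyl hydrogen. This returns the exocyclic alkene 34.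

Step 24. Facial selectivity in the oxidation of the silyl enol ether may be poor, because the axial C7 silyloxy group crowds the face that the angular methyl leaves open. The fallback sets out from 36 and lets the C7 hydroxyl direct the oxygen. Tf2O with 2,6-di-tert-butyl-4-methylpyridine should give the more substituted enol triflate F2. Me2CuLi then replaces the triflate by methyl to give the tetrasubstituted C1=C8a alkene F3. HF·pyridine buffered with pyridine cleaves the tertiary triethylsilyl ether ahead of the hindered secondary silyl ether and gives the homoallylic alcohol F4. VO(acac)2 with t-BuOOH delivers the epoxide oxygen on the face of that hydroxyl and gives the epoxide F5. Aqueous HClO4 in THF opens it at C1 in the trans-diaxial sense to give the 2′-O-silyl ether F6. HF·pyridine then removes the last silyl group and the route is rejoined at 40.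

Step 12. The allyl group may add to the other face of the ketone, which would give the C7 epimer. The fallback sets out from 12 and exchanges the order of the two allyl-type additions. Allylmagnesium bromide gives the homoallylic alcohol F7, Dess–Martin oxidation gives the allyl ketone F8, and 2-methylallylmagnesium chloride is added last. With the same intrinsic facial preference, the exchanged order gives the opposite configuration at C7 and returns to 17.

Further compounds
F1 | step 22 | 4-bromo-7-Cyp-1,4a-dimethyl-7-[(triethylsilyl)oxy]decahydronaphthalen-1-ol (trans-fused; C1 hydroxyl equatorial, C1 methyl axial) | CC1(C)[C@@H](Br)C[C@@H](O[Si](C)(C)C(C)(C)C)[C@@]1(C)[C@]1(O[Si](CC)(CC)CC)CC[C@@]2(C)[C@H](Br)CC[C@@](C)(O)[C@@H]2C1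
F2 | step 24 | C1=C8a enol triflate of 36 | CC1(C)[C@@H](Br)C[C@@H](O[Si](C)(C)C(C)(C)C)[C@@]1(C)[C@]1(O[Si](CC)(CC)CC)CC[C@@]2(C)[C@H](Br)CCC(OS(=O)(=O)C(F)(F)F)=C2C1
F3 | step 24 | 4-bromo-7-Cyp-1,4a-dimethyl-7-[(triethylsilyl)oxy]-2,3,4,4a,5,6,7,8-octahydronaphthalene (C1=C8a alkene) | CC1(C)[C@@H](Br)C[C@@H](O[Si](C)(C)C(C)(C)C)[C@@]1(C)[C@]1(O[Si](CC)(CC)CC)CC[C@@]2(C)[C@H](Br)CCC(C)=C2C1
F4 | step 24 | 5-bromo-2-Cyp-4a,8-dimethyl-1,2,3,4,4a,5,6,7-octahydronaphthalen-2-ol (free C7 hydroxyl, C1=C8a alkene) | CC1(C)[C@@H](Br)C[C@@H](O[Si](C)(C)C(C)(C)C)[C@@]1(C)[C@]1(O)CC[C@@]2(C)[C@H](Br)CCC(C)=C2C1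
F5 | step 24 | C1–C8a epoxide of F4, oxygen syn to the C7 hydroxyl and anti to the C4a methyl | CC1(C)[C@@H](Br)C[C@@H](O[Si](C)(C)C(C)(C)C)[C@@]1(C)[C@]1(O)CC[C@@]2(C)[C@H](Br)CC[C@@]3(C)O[C@@]23C1
F6 | step 24 | 2′-O-tert-butyldimethylsilyl ether of 40 | CC1(C)[C@@H](Br)C[C@@H](O[Si](C)(C)C(C)(C)C)[C@@]1(C)[C@]1(O)CC[C@@]2(C)[C@H](Br)CC[C@](C)(O)[C@]2(O)C1
F7 | step 12 | 1-Cyp-but-3-en-1-ol (carbinol epimers) | CC1(C)[C@@H](Br)C[C@@H](O[Si](C)(C)C(C)(C)C)[C@@]1(C)C(O)CC=C
F8 | step 12 | 1-Cyp-but-3-en-1-one | CC1(C)[C@@H](Br)C[C@@H](O[Si](C)(C)C(C)(C)C)[C@@]1(C)C(=O)CC=C
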